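The disconnection cuts ring A at two adjacent positions: the diaryl ether bond O–C6 and the bond from C1 to the ester carbon. Ring A carries three contiguous substituents, aryloxy at C6, carboxyl at C1 and prenyloxy at C2. A 3-alkoxybenzyne delivers exactly this pattern when a nucleophile adds at its remote carbon and an electrophile caps the anion beside the alkoxy group. In one operation the ring B phenoxide, the aryne and carbon dioxide are joined, and methyl iodide completes the ester in the same flask. The precursor is 5-methyl-3-(prenyloxy)-2-(trimethylsilyl)phenyl triflate, partnered with a ring B phenol whose benzylic alcohol is silyl-protected.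

Key step: step 8

Remarks
- Stereochemistry: the target has no stereocentre, no stereogenic axis and no E/Z-defined alkene (the double bond ends in two methyl groups), so one achiral compound is made and no stereocontrol is needed.
- Numbering: ring A is the benzoate ring (C1 CO2Me, C2 O-prenyl, C4 CH3, C6 O-aryl); ring B is the dimethoxyphenyl ring (C1′ O, C2′ CH2OH, C4′ and C6′ OMe); prenyl = 3-methylbut-2-en-1-yl.
- Structure check: in the silyl triflate the methyl group must be para to silicon and meta to both oxygens (5-methyl-3-prenyloxy locants). The isomer with methyl beside silicon would put the carboxyl next to a methyl group and is not used.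
- Protecting group: the benzylic alcohol is carried as a TIPS ether, not an acetal. It goes selectively onto the primary OH beside the free phenol, has no acidic proton, and leaves with buffered fluoride, whereas acid strong enough to open an alkyl acetal endangers the aryl prenyl ether.
- 2,4-Dimethoxyphenol is taken as a catalogue chemical.

Step 1
Reactants: 1 orcinol; 2 prenyl bromide
Product: 3 3-methyl-5-(prenyloxy)phenol
Conditions: K2CO3, acetone, reflux; 1 in threefold excess
Reagents that add atoms: none
Why: Williamson ether synthesis (SN2 of the potassium phenoxide at the primary allylic carbon of 2); the excess of the water-extractable diol biases the statistics towards the mono-ether, and K2CO3 in acetone favours O- over C-alkylation.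

Step 2
Reactants: 3 3-methyl-5-(prenyloxy)phenol
Product: 4 3-methyl-5-(prenyloxy)phenyl N-isopropylcarbamate
Conditions: i-PrNCO, Et3N (cat.), CH2Cl2, rt
Reagents that add atoms: isopropyl isocyanate, CC(C)N=C=O
Why: Amine-catalysed addition of the phenol O–H to the isocyanate (carbamoylation) leaves the prenyl ether untouched and installs a group that directs lithiation and can later be removed without strong nucleophiles.

Step 3
Reactants: 4 3-methyl-5-(prenyloxy)phenyl N-isopropylcarbamate
Product: 8 5-methyl-3-(prenyloxy)-2-(trimethylsilyl)phenyl N-isopropylcarbamate, via N-silyl carbamate 5 (not isolated), via aryllithium 6 (not isolated), via bis-silyl carbamate 7 (not isolated)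
Conditions: TMEDA, TBSOTf, Et2O, 0 °C → rt; n-BuLi, TMEDA, −78 °C; TMSCl, −78 °C → rt; cold aq NaHSO4 work-up
Reagents that add atoms: chlorotrimethylsilane, C[Si](C)(C)Cl
Why: Directed ortho-metalation: after in-situ N-silylation masks the N–H, n-BuLi/TMEDA removes the ring proton between the carbamate oxygen and the ether oxygen (activated by both), TMSCl silylates the aryllithium and the N–Si bond is hydrolysed on work-up; at −78 °C the allylic O–CH2 of the prenyl ether should be deprotonated more slowly than this doubly activated position.

Step 4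
Reactants: 8 5-methyl-3-(prenyloxy)-2-(trimethylsilyl)phenyl N-isopropylcarbamate
Product: 10 5-methyl-3-(prenyloxy)-2-(trimethylsilyl)phenyl trifluoromethanesulfonate, via silyl phenoxide 9 (not isolated)
Conditions: DBU, Et2NH, MeCN, 40 °C; then PhNTf2, rt
Reagents that add atoms: N-phenylbis(trifluoromethanesulfonimide), O=S(=O)(N(c1ccccc1)S(=O)(=O)C(F)(F)F)C(F)(F)F
Why: E1cB cleavage of the N-monosubstituted carbamate (DBU removes N–H, isopropyl isocyanate departs and is scavenged by Et2NH) frees the phenoxide, which PhNTf2 sulfonylates in the same flask (triflation); no fluoride, acid or strong nucleophile is present, so the aryl C–Si bond and the prenyl ether persist.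

Step 5
Reactants: 11 2,4-dimethoxyphenol
Product: 12 2-hydroxy-3,5-dimethoxybenzaldehyde
Conditions: MgCl2, Et3N, (CH2O)n, MeCN, reflux; dilute acid work-up
Reagents that add atoms: paraformaldehyde (as formaldehyde), C=O
Why: Casnati–Skattebøl ortho-formylation: the magnesium phenoxide delivers formaldehyde to the only free ortho position, and a second formaldehyde oxidises the benzylic alkoxide to the aldehyde by hydride transfer.

Step 6
Reactants: 12 2-hydroxy-3,5-dimethoxybenzaldehyde
Product: 13 2-(hydroxymethyl)-4,6-dimethoxyphenol
Conditions: NaBH4, MeOH, 0 °C; aq NH4Cl work-up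
Reagents that add atoms: none
Why: Borohydride reduction of an aryl aldehyde to the primary benzylic alcohol; the near-neutral work-up avoids acid-induced ortho-quinone methide formation from the electron-rich hydroxybenzyl alcohol.

Step 7
Reactants: 13 2-(hydroxymethyl)-4,6-dimethoxyphenol
Product: 14 4,6-dimethoxy-2-{[(triisopropylsilyl)oxy]methyl}phenol
Conditions: TIPSCl, imidazole, CH2Cl2, 0 °C → rt
Reagents that add atoms: chlorotriisopropylsilane, CC(C)[Si](Cl)(C(C)C)C(C)C
Why: Chemoselective silyl ether formation: the primary alcohol reacts with the bulky chlorosilane much faster than the phenol, which is flanked by two ortho substituents and hydrogen-bonded to the neighbouring methoxy group.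

Step 8
Reactants: 10 5-methyl-3-(prenyloxy)-2-(trimethylsilyl)phenyl trifluoromethanesulfonate; 14 4,6-dimethoxy-2-{[(triisopropylsilyl)oxy]methyl}phenol; 15 carbon dioxide
Product: 20 methyl 2-[4,6-dimethoxy-2-({[triisopropylsilyl]oxy}methyl)phenoxy]-4-methyl-6-(prenyloxy)benzoate, via potassium phenoxide 16 (not isolated), via aryne 17 (not isolated), via arylpotassium 18 (not isolated), via potassium carboxylate 19 (not isolated)
Conditions: 14, KH, THF, 0 °C; 18-crown-6, KF, CO2 (1 atm); 10 added slowly, 0 °C → rt; then MeI, DMF, rt
Reagents that add atoms: iodomethane, CI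
Why: Proposed new method: fluoride attacks silicon of 10 and triflate leaves to give aryne 17; phenoxide 16 adds to the aryne carbon remote from the prenyloxy group (the former C–OTf carbon) to give arylpotassium 18, whose carbanion lies between the two oxygen-bearing carbons and is carboxylated by dissolved CO2 to 19, which MeI then O-methylates. The closest known reaction type is the fluoride-induced three-component coupling of arynes with nitrogen nucleophiles and CO2 to give anthranilic acid derivatives, together with the two-component O-arylation of phenols by silylaryl triflates; an aryloxide in the three-component manifold is the untested extension. No ring is closed and no stereocentre is formed. The regiochemistry needed (aryloxy at C6, carboxyl at C1) is secured by the C2 alkoxy group, which distorts the aryne and inductively stabilises negative charge on the adjacent carbon, so that nucleophiles add at the distal carbon. Carboxylation should outrun protonation because every acidic proton is removed beforehand (phenol deprotonated with KH, benzylic OH silylated, THF in place of MeCN) and the aryne is kept dilute under a CO2 atmosphere.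

Step 9
Reactants: 20 methyl 2-[4,6-dimethoxy-2-({[triisopropylsilyl]oxy}methyl)phenoxy]-4-methyl-6-(prenyloxy)benzoate
Product: 21 methyl 2-[2-(hydroxymethyl)-4,6-dimethoxyphenoxy]-4-methyl-6-[(3-methylbut-2-en-1-yl)oxy]benzoate
Conditions: TBAF, AcOH, THF, 0 °C → rt
Reagents that add atoms: none
Why: Fluoride-mediated desilylation of a primary silyl ether, driven by Si–F bond formation; acetic acid buffers the liberated alkoxide so that the methyl ester is not attacked, and the aryl prenyl ether and diaryl ether are inert to fluoride.

Compound list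
1 | orcinol (5-methylbenzene-1,3-diol) | Cc1cc(O)cc(O)c1 | starting material
2 | prenyl bromide (1-bromo-3-methylbut-2-ene) | CC(C)=CCBr | starting material
3 | 3-methyl-5-(prenyloxy)phenol | Cc1cc(O)cc(OCC=C(C)C)c1 | intermediate
4 | 3-methyl-5-(prenyloxy)phenyl N-isopropylcarbamate | CC(C)NC(=O)Oc1cc(C)cc(OCC=C(C)C)c1 | intermediate
5 | 3-methyl-5-(prenyloxy)phenyl N-(tert-butyldimethylsilyl)-N-isopropylcarbamate | CC(C)N(C(=O)Oc1cc(C)cc(OCC=C(C)C)c1)[Si](C)(C)C(C)(C)C | intermediate (not isolated)
6 | 2-lithio-5-methyl-3-(prenyloxy)phenyl N-(tert-butyldimethylsilyl)-N-isopropylcarbamate | CC(C)N(C(=O)Oc1cc(C)cc(OCC=C(C)C)c1[Li])[Si](C)(C)C(C)(C)C | intermediate (not isolated)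
7 | 5-methyl-3-(prenyloxy)-2-(trimethylsilyl)phenyl N-(tert-butyldimethylsilyl)-N-isopropylcarbamate | CC(C)N(C(=O)Oc1cc(C)cc(OCC=C(C)C)c1[Si](C)(C)C)[Si](C)(C)C(C)(C)C | intermediate (not isolated)
8 | 5-methyl-3-(prenyloxy)-2-(trimethylsilyl)phenyl N-isopropylcarbamate | CC(C)NC(=O)Oc1cc(C)cc(OCC=C(C)C)c1[Si](C)(C)C | intermediate
9 | 5-methyl-3-(prenyloxy)-2-(trimethylsilyl)phenol, present as its DBU-H+ phenoxide | Cc1cc(O)c([Si](C)(C)C)c(OCC=C(C)C)c1 | intermediate (not isolated)
10 | 5-methyl-3-(prenyloxy)-2-(trimethylsilyl)phenyl trifluoromethanesulfonate (aryne precursor) | C[Si](C)(C)c1c(OCC=C(C)C)cc(C)cc1OS(=O)(=O)C(F)(F)F | intermediate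
11 | 2,4-dimethoxyphenol | COc1ccc(O)c(OC)c1 | starting material
12 | 2-hydroxy-3,5-dimethoxybenzaldehyde | COc1cc(C=O)c(O)c(OC)c1 | intermediate
13 | 2-(hydroxymethyl)-4,6-dimethoxyphenol | COc1cc(CO)c(O)c(OC)c1 | intermediate
14 | 4,6-dimethoxy-2-{[(triisopropylsilyl)oxy]methyl}phenol | COc1cc(CO[Si](C(C)C)(C(C)C)C(C)C)c(O)c(OC)c1 | intermediate
15 | carbon dioxide | O=C=O | starting material
16 | potassium 4,6-dimethoxy-2-{[(triisopropylsilyl)oxy]methyl}phenoxide | [K+].[O-]c1c(CO[Si](C(C)C)(C(C)C)C(C)C)cc(OC)cc1OC | intermediate (not isolated)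
17 | 5-methyl-3-(prenyloxy)benzyne (1,2-didehydro-5-methyl-3-(prenyloxy)benzene) | CC1=CC#CC(OCC=C(C)C)=C1 | intermediate (not isolated)
18 | {2-[4,6-dimethoxy-2-({[triisopropylsilyl]oxy}methyl)phenoxy]-4-methyl-6-(prenyloxy)phenyl}potassium | [K]c1c(OCC=C(C)C)cc(C)cc1Oc1c(CO[Si](C(C)C)(C(C)C)C(C)C)cc(OC)cc1OC | intermediate (not isolated)
19 | potassium 2-[4,6-dimethoxy-2-({[triisopropylsilyl]oxy}methyl)phenoxy]-4-methyl-6-(prenyloxy)benzoate | [K+].[O-]C(=O)c1c(OCC=C(C)C)cc(C)cc1Oc1c(CO[Si](C(C)C)(C(C)C)C(C)C)cc(OC)cc1OC | intermediate (not isolated)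
20 | methyl 2-[4,6-dimethoxy-2-({[triisopropylsilyl]oxy}methyl)phenoxy]-4-methyl-6-(prenyloxy)benzoate | COC(=O)c1c(OCC=C(C)C)cc(C)cc1Oc1c(CO[Si](C(C)C)(C(C)C)C(C)C)cc(OC)cc1OC | intermediate
21 | methyl 2-[2-(hydroxymethyl)-4,6-dimethoxyphenoxy]-4-methyl-6-[(3-methylbut-2-en-1-yl)oxy]benzoate | COC(=O)c1c(OCC=C(C)C)cc(C)cc1Oc1c(CO)cc(OC)cc1OC | target

Total step count: 9 (steps 1–4 for the ring A arm, steps 5–7 for the ring B arm, steps 8 and 9 after convergence).
Longest linear sequence: 6 steps (1 → 3 → 4 → 8 → 10 → 20 → 21).

Steps most likely to fail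

Step 8 (three-component coupling). The arylpotassium may be protonated before it meets CO2, giving the simple diaryl ether. The phenoxide may be held back as its CO2 adduct, so that the aryne self-reacts or the adduct adds with acyl transfer. The di-ortho-substituted phenoxide may also add too slowly. The fallback sets out from phenol 14 and returns at ester 20, using only known nucleophilic aromatic substitution and oxidation chemistry. Commercial 2,6-difluoro-4-methylbenzaldehyde is treated with one equivalent of prenol and NaH in THF at 0 °C to give 2-fluoro-4-methyl-6-(prenyloxy)benzaldehyde F1. Phenol 14 with K2CO3 in DMF at about 100 °C (as phenoxide 16) then displaces the remaining ortho-fluoride, which the formyl group activates, to give 2-[4,6-dimethoxy-2-({[triisopropylsilyl]oxy}methyl)phenoxy]-4-methyl-6-(prenyloxy)benzaldehyde F2. Pinnick oxidation (NaClO2, NaH2PO4, excess 2-methyl-2-butene, t-BuOH/H2O) gives 2-[4,6-dimethoxy-2-({[triisopropylsilyl]oxy}methyl)phenoxy]-4-methyl-6-(prenyloxy)benzoic acid F3. K2CO3 and MeI in DMF then convert F3 through carboxylate 19 into 20.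

Step 3 (ortho-silylation). n-BuLi may deprotonate the allylic O–CH2 of the prenyl ether, with Wittig rearrangement, in competition with ring lithiation; incomplete N-silylation would also let the carbamate collapse. The fallback sets out from orcinol 1 and returns at triflate 10, replacing C–H lithiation by halogen–lithium exchange and a retro-Brook shift. Orcinol is iodinated between the hydroxyl groups (I2, NaHCO3, THF/H2O, 0 °C) to give 2-iodo-5-methylbenzene-1,3-diol F4. Mono-O-alkylation with 2 (K2CO3, acetone) gives 2-iodo-5-methyl-3-(prenyloxy)phenol F5, and HMDS at 70 °C gives [2-iodo-5-methyl-3-(prenyloxy)phenoxy]trimethylsilane F6. n-BuLi in THF at −100 → −78 °C exchanges iodine faster than it deprotonates any C–H, giving [2-(trimethylsilyloxy)-4-methyl-6-(prenyloxy)phenyl]lithium F7. Its silyl group migrates from oxygen to carbon to give lithium 5-methyl-3-(prenyloxy)-2-(trimethylsilyl)phenoxide F8, the lithium salt of 9. Tf2O added at −78 °C then gives 10.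

Step 1 (mono-prenylation). Over-alkylation to the bis-ether and C-prenylation of the very electron-rich resorcinol ring under basic conditions may leave little mono-ether. The fallback sets out from orcinol 1 and returns at carbamate 4 by reversing the order of the first two operations. Orcinol and one equivalent of isopropyl isocyanate (cat. Et3N, THF) give 3-hydroxy-5-methylphenyl N-isopropylcarbamate F9. The statistical step thus becomes an O-selective acylation, and the bis-carbamate can be cleaved back to orcinol. The single remaining phenol, now on a less nucleophilic ring, is then prenylated under neutral Mitsunobu conditions (prenol, PPh3, DIAD, THF, 0 °C) to give 4.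

Further compounds
F1 | step 8 | 2-fluoro-4-methyl-6-(prenyloxy)benzaldehyde | O=Cc1c(F)cc(C)cc1OCC=C(C)C
F2 | step 8 | 2-[4,6-dimethoxy-2-({[triisopropylsilyl]oxy}methyl)phenoxy]-4-methyl-6-(prenyloxy)benzaldehyde | O=Cc1c(OCC=C(C)C)cc(C)cc1Oc1c(CO[Si](C(C)C)(C(C)C)C(C)C)cc(OC)cc1OC
F3 | step 8 | 2-[4,6-dimethoxy-2-({[triisopropylsilyl]oxy}methyl)phenoxy]-4-methyl-6-(prenyloxy)benzoic acid | OC(=O)c1c(OCC=C(C)C)cc(C)cc1Oc1c(CO[Si](C(C)C)(C(C)C)C(C)C)cc(OC)cc1OC
F4 | step 3 | 2-iodo-5-methylbenzene-1,3-diol | Cc1cc(O)c(I)c(O)c1
F5 | step 3 | 2-iodo-5-methyl-3-(prenyloxy)phenol | Cc1cc(O)c(I)c(OCC=C(C)C)c1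
F6 | step 3 | [2-iodo-5-methyl-3-(prenyloxy)phenoxy]trimethylsilane | Cc1cc(O[Si](C)(C)C)c(I)c(OCC=C(C)C)c1
F7 | step 3 | [2-(trimethylsilyloxy)-4-methyl-6-(prenyloxy)phenyl]lithium | Cc1cc(O[Si](C)(C)C)c([Li])c(OCC=C(C)C)c1
F8 | step 3 | lithium 5-methyl-3-(prenyloxy)-2-(trimethylsilyl)phenoxide | [Li+].[O-]c1cc(C)cc(OCC=C(C)C)c1[Si](C)(C)C
F9 | step 1 | 3-hydroxy-5-methylphenyl N-isopropylcarbamate | CC(C)NC(=O)Oc1cc(C)cc(O)c1
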